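## Analysis of the target

Aikupikoxide D (23) is a monocyclic 1,2-dioxane with ring atoms O1, O2, C3, C4, C5 and C6; the carbon chain is numbered here from the ester carbon C1 to the carbinol carbon C14. C3 carries the methyl propanoate branch (C1, and C2 with its methyl group). C6 is fully substituted, bearing a methyl group and the chain C7–C14, which holds a C9 ketone conjugated to a C10 exo-methylene and ends in the C14 tertiary alcohol. The three stereocentres are 2S, 3S and 6R: C2 and C3 are neighbours (C2 methyl and C3 oxygen anti along the extended chain), and C6 lies across the ring from C3 with C7 cis to the C3 branch. The O–O bond excludes hydrogenation, dissolving and low-valent metals and hot base; C3–H can be lost with O–O cleavage, and once C1 is a carbonyl group C2–H is placed for β-elimination of the peroxide, while the α-methylene ketone is a reactive Michael acceptor. The hard part is closing the peroxide ring at a quaternary carbon whose two carbon arms (methyl and C7) differ little in size and whose only stereochemical neighbour, C3, is three bonds away. The strategy rests on one feature: C6 has no hydrogen and C7 is a methylene, so a C6=C7 1,1-disubstituted alkene attacked at C6 by a C3 hydroperoxide leaves a C7–metal bond without any β-hydrogen, which can only be consumed by forming the C7–C8 bond.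

## Retrosynthetic reasoning

**C1 oxidation level (23 ⇒ 22 ⇒ 21 ⇒ 20).** No skeletal bond is cut; C1 is taken back to a silyl-protected primary alcohol. While C1 is an ether, C2–H is not acidic, so the β-peroxy carbonyl arrangement that can expel the peroxide exists only in the last two steps. The forward steps must remove two silyl groups, oxidise one primary alcohol and esterify without base.

**C10=CH2 and C9–C10 (20 ⇒ 19 ⇒ 18 ⇒ 12 + 16).** The exo-methylene is cut first, as the olefination of a phosphorus-bearing C10 with a one-carbon aldehyde; then the C9–C10 bond is cut between aldehyde 12 and carbanion 17 of phosphonate 16. This divides the molecule into the peroxide half and an achiral chain. The phosphorus group makes C10 nucleophilic and later places the alkene at C10 only, which a direct α-methylenation of a C9 ketone flanked by two methylenes could not do. The forward reaction needs a carbanion mild enough to spare the O–O bond.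

**Phosphonate 16 (16 ⇒ 15 ⇒ 14 ⇒ 13).** The C10–P bond and the two C14–methyl bonds are cut, leading to bromo ester 13. An Arbuzov reaction and a double Grignard addition are all that is needed.

**C9 aldehyde (12 ⇒ 11).** The aldehyde is the tautomer of the enol that oxidation of a C9–boron bond on a C8=C9 alkene delivers. No skeletal bond is cut; the boronate is the handle the key step leaves behind.

**Key disconnection (11 ⇒ 9 + 10).** The C6–O1 and C7–C8 bonds are cut together. Backwards, the dioxane opens to hydroperoxy alkene 9 and the three-carbon arm at C6 shrinks to the alkene methylene C7, with C8 and C9 coming from vinylboronate 10. The cut is made here because it is the only place where the ring, the quaternary stereocentre and a carbon–carbon bond can be formed in one catalytic event from an achiral alkene. The forward reaction must add the hydroperoxide oxygen to one face of the alkene under a chiral divalent palladium catalyst and trap the alkylpalladium species by Heck insertion.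

**C3–O bond (9 ⇒ 8 ⇒ 7).** The hydroperoxide is taken back to mesylate 8 and alcohol 7 of opposite C3 configuration. Substitution with inversion is the only stereospecific way to place a peroxide oxygen on a secondary carbon, and it lets the C3 configuration be set as an alcohol by a reliable aldol reaction.

**C2–C3 bond (7 ⇒ 6 ⇒ 5 ⇒ 2 + 3, 2 ⇒ 1).** The bond between the two adjacent stereocentres is cut as a syn-aldol reaction of imide 3 (through boron enolate 4) with aldehyde 2, which comes from ester 1. Both centres are set in one step, before any peroxide exists, and the alkene needed for the key step is already in the aldehyde.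

## Alternatives that were turned down

**Alternative 1:** Arene-derived diene and singlet oxygen.
- Disconnection: both ring C–O bonds (C3–O2 and C6–O1) at once, with a temporary C2–C7 bond holding the future side-chain carbons in a carbocycle.
- Forward key step: photooxygenation of diene acetonide A1 adds singlet oxygen across the diene termini, anti to the acetonide, to give the bicyclic endoperoxide A2. Later the C4=C5 bond is reduced with diimide, the acetonide is removed and the C2–C7 glycol is cleaved.
- For it: the [4+2] addition is the most dependable way to make a 1,2-dioxane. It forms the quaternary C6–O bond with no selectivity question, and the bicycle guarantees the cis relation of C2 and C7. On these points it is stronger than the chosen route.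
- Against it: glycol cleavage delivers C2 as an aldehyde carbon next to the peroxide-bearing C3. Turning it into the CH(CH3)CO2Me stereocentre needs two C–C bonds and a new control element beside a base-sensitive α-peroxy methine. The C2 and C7 aldehydes appear together and must be told apart. Read backwards through an anti addition, the 3S,6R configuration maps onto the (1R,2S) form of A1, which by this analysis is the antipode of what the usual dioxygenase fermentation supplies.
- Comparison: the chosen route sets C2 and C3 together by an aldol reaction and pays with an unproven ring closure. Alternative 1 has the safe ring closure but an unsolved C2 problem and a longer redox sequence.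

**Alternative 2:** Ring-closing metathesis across a preformed peroxide.
- Disconnection: the C4=C5 bond of a 3,6-dihydro-1,2-dioxine; the ring is closed by C–C bond formation across a peroxide that already links C3 and C6.
- Forward key step: second-generation Hoveyda–Grubbs catalyst closes the acyclic bis-allylic peroxide A3 to dihydrodioxine A4; diimide then saturates C4=C5.
- For it: six-membered ring closure between two monosubstituted alkenes is predictable, the ring-forming step creates no stereocentre, and A4 already carries C7–C9 at the right oxidation level as an acetal. In these respects it is stronger than the chosen route.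
- Against it: the whole stereochemical problem moves into A3. Making it means joining a peroxide oxygen to a tertiary allylic C6 or a secondary allylic C3 with full stereocontrol. Tertiary allylic peroxides are hard to obtain enantiopure and prone to allylic peroxy rearrangement, and substitution at a secondary allylic carbon competes with SN2′ attack and elimination. The ruthenium carbene must also tolerate an allylic O–O bond.
- Comparison: the chosen route creates C6 in the ring-forming step from an achiral alkene under catalyst control and needs no alkene reduction afterwards; it gives up the certainty of the metathesis.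

**Alternative 3:** Oxetane strain release.
- Disconnection: the C6–O1 bond, by intramolecular opening of a 2,2-disubstituted oxetane (O, C6, C7, C8) by the C3 hydroperoxide.
- Forward key step: catalytic Me3SiOTf activates the oxetane of A5, the hydroperoxide attacks C6 with inversion in a 6-exo closure, and the oxetane oxygen becomes the C8 hydroxyl of hydroxyethyl dioxane A6.
- For it: Lewis-acid opening of oxetanes by hydroperoxides is an established route to tertiary peroxides, no transition metal meets the hydroperoxide, and the C6 configuration is transferred rather than induced. On precedent and chemoselectivity it is stronger than the chosen route.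
- Against it: C6 must first be made as an enantiopure quaternary oxetane carbon whose two arms are plain methylene groups, and carried through the aldol, the reduction and the peroxide displacement. Ionisation at the tertiary centre can leak configuration. A6 ends at C8, so a one-carbon homologation is needed before the C9–C10 bond can be made.
- Comparison: the chosen route reaches the C9 aldehyde in two steps from a simple alkene and makes C6 catalytically, at the price of an unprecedented step. Alternative 3 is safer chemistry but several steps longer. Its logic, a stepwise ionic closure at C6, is kept as the fallback for the key step.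

Key step: step 7

Assumption: the facial preference of the binaphthyl bis(oxazoline)–palladium catalyst is taken to carry over from alkenyl phenols to the hydroperoxide, which assigns the (R,R) ligand to the 6R product; if the sense proves reversed, the (S,S) ligand is used in the same step.

## Route

Step 1
Reactants: 1 ethyl 4-methylpent-4-enoate
Product: 2 4-methylpent-4-enal
Conditions: iBu2AlH (1.05 equiv), CH2Cl2, −78 °C; MeOH, then aq. potassium sodium tartrate
Reagents that add atoms: none
Why: Partial reduction of an ester at −78 °C stops at the aluminium hemiacetal, which releases the aldehyde only on aqueous work-up; the volatile aldehyde is kept as a dried CH2Cl2 solution and used at once.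

Step 2
Reactants: 2 4-methylpent-4-enal; 3 (S)-4-benzyl-3-propanoyloxazolidin-2-one
Product: 5 (4S)-4-benzyl-3-[(2S,3R)-3-hydroxy-2,6-dimethylhept-6-enoyl]-1,3-oxazolidin-2-one, via dibutylboron Z-enolate 4 (not isolated)
Conditions: Bu2BOTf, Et3N, CH2Cl2, 0 °C; then 2, −78 → 0 °C; pH 7 phosphate buffer, MeOH, 30% H2O2, 0 °C
Reagents that add atoms: none
Why: Evans syn-aldol reaction: soft enolisation gives the Z-boron enolate 4, which adds to the aldehyde through a chair Zimmerman–Traxler transition state on the face away from the benzyl group, setting C2 (S) and C3 (R) as the syn pair. The oxidative work-up only cleaves boron–carbon and boron–oxygen bonds and leaves the 1,1-disubstituted alkene alone.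

Step 3
Reactants: 5 (4S)-4-benzyl-3-[(2S,3R)-3-hydroxy-2,6-dimethylhept-6-enoyl]-1,3-oxazolidin-2-one
Product: 6 (2R,3R)-2,6-dimethylhept-6-ene-1,3-diol
Conditions: LiBH4, MeOH (1 equiv), THF, 0 °C → rt
Reagents that add atoms: none
Why: Reductive removal of the auxiliary: hydride attacks the exocyclic imide carbonyl and gives the primary alcohol without touching C2 (the descriptor changes to R only because C1 loses priority); the oxazolidinone is recovered.

Step 4
Reactants: 6 (2R,3R)-2,6-dimethylhept-6-ene-1,3-diol
Product: 7 (2R,3R)-1-[(tert-butyldimethylsilyl)oxy]-2,6-dimethylhept-6-en-3-ol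
Conditions: TBSCl (1.05 equiv), imidazole, CH2Cl2, −10 → 0 °C
Reagents that add atoms: tert-butyldimethylsilyl chloride, CC(C)(C)[Si](C)(C)Cl
Why: Silylation is selective for the primary over the hindered secondary hydroxyl at low temperature; the ether keeps C1 at the alcohol level so that C2–H stays non-acidic until the peroxide ring and the enone are in place.

Step 5
Reactants: 7 (2R,3R)-1-[(tert-butyldimethylsilyl)oxy]-2,6-dimethylhept-6-en-3-ol
Product: 8 (2R,3R)-1-[(tert-butyldimethylsilyl)oxy]-2,6-dimethylhept-6-en-3-yl methanesulfonate
Conditions: MsCl, Et3N, CH2Cl2, 0 °C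
Reagents that add atoms: methanesulfonyl chloride, CS(=O)(=O)Cl
Why: Sulfonylation at oxygen leaves the C3 configuration untouched and turns the hydroxyl into the leaving group for the one substitution step of the route.

Step 6
Reactants: 8 (2R,3R)-1-[(tert-butyldimethylsilyl)oxy]-2,6-dimethylhept-6-en-3-yl methanesulfonate
Product: 9 tert-butyl{[(2R,3S)-3-hydroperoxy-2,6-dimethylhept-6-en-1-yl]oxy}dimethylsilane (hydroperoxy alkene)
Conditions: 50% aq. H2O2 (large excess), KOH, MeOH/THF, 0 °C → rt
Reagents that add atoms: hydrogen peroxide, OO
Why: SN2 displacement of a secondary sulfonate by the hydroperoxide anion, an α-effect nucleophile, goes with inversion and turns 3R into the 3S configuration of the target. The large excess of H2O2 suppresses a second alkylation to the dialkyl peroxide, and the medium leaves the silyl ether and the alkene alone.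

Step 7
Reactants: 9 tert-butyl{[(2R,3S)-3-hydroperoxy-2,6-dimethylhept-6-en-1-yl]oxy}dimethylsilane; 10 4,4,5,5-tetramethyl-2-vinyl-1,3,2-dioxaborolane
Product: 11 tert-butyldimethyl{(2R)-2-[(3S,6R)-6-methyl-6-[(2E)-3-(4,4,5,5-tetramethyl-1,3,2-dioxaborolan-2-yl)prop-2-en-1-yl]-1,2-dioxan-3-yl]propoxy}silane (dioxane alkenylboronate)
Conditions: Pd(OCOCF3)2 (10 mol %), (R,R)-Bn-BOXAX [(R)-2,2′-bis((4R)-4-benzyl-4,5-dihydrooxazol-2-yl)-1,1′-binaphthyl] (40 mol %), p-benzoquinone (4 equiv), 10 (5 equiv), CH2Cl2, rt
Reagents that add atoms: none
Why: Proposed new method: a domino peroxypalladation–Heck reaction, in which the complex of Pd(OCOCF3)2 with the bis(oxazoline) binds the C6=C7 alkene, the terminal hydroperoxide oxygen adds to the more substituted carbon C6 (C6–O1 bond), and the resulting C7–palladium species, which has no β-hydrogen because C6 is quaternary, inserts vinylboronate 10 at its unsubstituted terminus (C7–C8 bond) before β-hydride elimination from C8 releases the (E)-alkenylboronate and zerovalent palladium, which benzoquinone returns to the divalent state. The closest known reaction types are the enantioselective domino Wacker–Heck cyclisation of 2-(3-methylbut-3-enyl)phenols to 2-methyl-2-alkenylchromans under this catalyst system and the Pd(OAc)2/benzoquinone cyclisation of unsaturated hydroperoxides to 1,2-dioxanes. The dioxane ring closes in the 6-exo-trig mode. C6, the only new stereocentre, is set by the ligand, which selects the alkene face; the C3 branch sits equatorial in the chair-like closure but hardly distinguishes the C6 methyl from the C6 CH2–palladium arm. The step therefore needs catalyst-controlled facial selectivity, and the C6 epimer that may accompany 11 (C7 cis to the C3 branch) should be separable by chromatography. The substrate secures the domino because the 1,1-disubstituted alkene rules out Wacker-type β-hydride collapse, and because the pinacol boronate is a neutral Heck acceptor that places palladium next to boron after insertion, so that elimination can only give the C8=C9 alkene. Base-free conditions at room temperature are chosen to hold back palladium-induced dehydration of the secondary hydroperoxide to the C3 ketone and transmetalation of the boronate.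

Step 8
Reactants: 11 dioxane alkenylboronate
Product: 12 3-[(3R,6S)-6-{(2R)-1-[(tert-butyldimethylsilyl)oxy]propan-2-yl}-3-methyl-1,2-dioxan-3-yl]propanal
Conditions: NaBO3·4H2O (4 equiv), THF/H2O (1:1), rt
Reagents that add atoms: sodium perborate, [Na+].[Na+].O[B-]1(O)OO[B-](O)(O)OO1
Why: Oxidation of the carbon–boron bond: perborate adds to boron, the alkenyl group migrates to oxygen, and hydrolysis gives the enol and hence the C9 aldehyde. This nucleophilic oxidant does not attack the dialkyl peroxide or the silyl ether.

Step 9
Reactants: 13 ethyl 5-bromopentanoate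
Product: 14 ethyl 5-(diethoxyphosphoryl)pentanoate
Conditions: P(OEt)3 (1.5 equiv), neat, 150 °C
Reagents that add atoms: triethyl phosphite, CCOP(OCC)OCC
Why: Michaelis–Arbuzov reaction of a primary bromide; the volatile bromoethane is distilled out as it forms.

Step 10
Reactants: 14 ethyl 5-(diethoxyphosphoryl)pentanoate
Product: 15 diethyl (5-hydroxy-5-methylhexyl)phosphonate
Conditions: MeMgBr (2.3 equiv), THF, −20 → 0 °C; aq. NH4Cl
Reagents that add atoms: methylmagnesium bromide, C[Mg]Br
Why: Double Grignard addition to the carboxylic ester gives the C14 tertiary alcohol; the phosphonate diester is far less electrophilic and its α-protons are not removed by MeMgBr at 0 °C.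

Step 11
Reactants: 15 diethyl (5-hydroxy-5-methylhexyl)phosphonate
Product: 16 diethyl {5-methyl-5-[(triethylsilyl)oxy]hexyl}phosphonate
Conditions: TESOTf, 2,6-lutidine, CH2Cl2, 0 °C
Reagents that add atoms: triethylsilyl trifluoromethanesulfonate, CC[Si](CC)(CC)OS(=O)(=O)C(F)(F)F
Why: A silyl triflate with a hindered pyridine base silylates the tertiary alcohol, so that the coupling needs one equivalent of base and no alkoxide accompanies the carbanion.

Step 12
Reactants: 16 diethyl {5-methyl-5-[(triethylsilyl)oxy]hexyl}phosphonate; 12 3-[(3R,6S)-6-{(2R)-1-[(tert-butyldimethylsilyl)oxy]propan-2-yl}-3-methyl-1,2-dioxan-3-yl]propanal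
Product: 18 diethyl {3-hydroxy-8-methyl-1-[6-{(2R)-1-[(tert-butyldimethylsilyl)oxy]propan-2-yl}-3-methyl-1,2-dioxan-3-yl]-8-[(triethylsilyl)oxy]nonan-4-yl}phosphonate (β-hydroxyphosphonate; ring and side chain configured as in 12; both configurations at C9 and C10), via α-lithio phosphonate 17 (not isolated)
Conditions: 16 (1.5 equiv), nBuLi (1.45 equiv), THF, −78 °C; then 12, −78 °C; aq. NH4Cl
Reagents that add atoms: none
Why: The α-lithio phosphonate 17 adds to the aldehyde at −78 °C and forms the C9–C10 bond; without a second stabilising group the adduct does not collapse to an alkene, and at this temperature the stabilised carbanion is expected to leave the dialkyl peroxide alone. The uncontrolled C9 and C10 centres are removed in the next two steps.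

Step 13
Reactants: 18 β-hydroxyphosphonate
Product: 19 diethyl {8-methyl-1-[(3R,6S)-6-{(2R)-1-[(tert-butyldimethylsilyl)oxy]propan-2-yl}-3-methyl-1,2-dioxan-3-yl]-3-oxo-8-[(triethylsilyl)oxy]nonan-4-yl}phosphonate (β-ketophosphonate; both C10 epimers)
Conditions: Dess–Martin periodinane, NaHCO3, CH2Cl2, 0 °C → rt
Reagents that add atoms: none
Why: Dess–Martin oxidation of the secondary alcohol under buffered, non-basic conditions gives the β-ketophosphonate; the peroxide and both silyl ethers are inert to the reagent.

Step 14
Reactants: 19 β-ketophosphonate
Product: 20 1-[(3R,6S)-6-{(2R)-1-[(tert-butyldimethylsilyl)oxy]propan-2-yl}-3-methyl-1,2-dioxan-3-yl]-8-methyl-4-methylidene-8-[(triethylsilyl)oxy]nonan-3-one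
Conditions: 37% aq. HCHO (excess), K2CO3, THF/H2O, rt
Reagents that add atoms: formaldehyde, C=O
Why: Horner–Wadsworth–Emmons olefination with formaldehyde: carbonate deprotonates the α-substituted β-ketophosphonate, which adds to the very electrophilic aldehyde and expels diethyl phosphate, placing the exo-methylene on C10 and nowhere else. Excess formaldehyde keeps the phosphonate anion from adding to the enone as it forms.

Step 15
Reactants: 20 bis-silyl enone
Product: 21 1-[(3R,6S)-6-[(2R)-1-hydroxypropan-2-yl]-3-methyl-1,2-dioxan-3-yl]-8-hydroxy-8-methyl-4-methylidenenonan-3-one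
Conditions: HF·pyridine, pyridine, THF, 0 °C → rt
Reagents that add atoms: none
Why: Buffered fluoride cleaves the primary tert-butyldimethylsilyl and the tertiary triethylsilyl ether in one operation under conditions that are neither basic nor reducing, so the enone and the peroxide should survive.

Step 16
Reactants: 21 enone diol
Product: 22 (2S)-2-[(3S,6R)-6-(8-hydroxy-8-methyl-4-methylidene-3-oxononyl)-6-methyl-1,2-dioxan-3-yl]propanoic acid
Conditions: TEMPO (0.2 equiv), PhI(OAc)2 (2.5 equiv), MeCN/H2O (1:1), rt
Reagents that add atoms: water, O
Why: Oxoammonium-mediated oxidation takes the primary alcohol through the aldehyde hydrate to the acid. The tertiary alcohol cannot be oxidised, and the weakly acidic medium avoids enolisation at C2 and β-elimination of the peroxide.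

Step 17
Reactants: 22 (2S)-2-[(3S,6R)-6-(8-hydroxy-8-methyl-4-methylidene-3-oxononyl)-6-methyl-1,2-dioxan-3-yl]propanoic acid
Product: 23 aikupikoxide D, methyl (2S)-2-[(3S,6R)-6-(8-hydroxy-8-methyl-4-methylidene-3-oxononyl)-6-methyl-1,2-dioxan-3-yl]propanoate
Conditions: TMSCHN2 (1.2 equiv), toluene/MeOH (4:1), 0 °C, 10 min; AcOH quench
Reagents that add atoms: trimethylsilyldiazomethane, C[Si](C)(C)C=[N+]=[N-]
Why: Methylation of the carboxylic acid by the diazoalkane in methanol is fast at 0 °C and needs no base, so C2 is not epimerised and the peroxide is not eliminated. A small excess and a short reaction time keep the slower dipolar cycloaddition to the enone in check.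

## Compound list

1 | ethyl 4-methylpent-4-enoate | CCOC(=O)CCC(C)=C | starting material
2 | 4-methylpent-4-enal | C=C(C)CCC=O | intermediate
3 | (S)-4-benzyl-3-propanoyloxazolidin-2-one | CCC(=O)N1[C@@H](Cc2ccccc2)COC1=O | starting material
4 | (4S)-4-benzyl-3-[(1Z)-1-(dibutylboranyloxy)prop-1-en-1-yl]-1,3-oxazolidin-2-one (dibutylboron Z-enolate) | C/C=C(\OB(CCCC)CCCC)N1[C@@H](Cc2ccccc2)COC1=O | intermediate
5 | (4S)-4-benzyl-3-[(2S,3R)-3-hydroxy-2,6-dimethylhept-6-enoyl]-1,3-oxazolidin-2-one | C=C(C)CC[C@@H](O)[C@H](C)C(=O)N1[C@@H](Cc2ccccc2)COC1=O | intermediate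
6 | (2R,3R)-2,6-dimethylhept-6-ene-1,3-diol | C=C(C)CC[C@@H](O)[C@H](C)CO | intermediate
7 | (2R,3R)-1-[(tert-butyldimethylsilyl)oxy]-2,6-dimethylhept-6-en-3-ol | C=C(C)CC[C@@H](O)[C@H](C)CO[Si](C)(C)C(C)(C)C | intermediate
8 | (2R,3R)-1-[(tert-butyldimethylsilyl)oxy]-2,6-dimethylhept-6-en-3-yl methanesulfonate | C=C(C)CC[C@@H](OS(C)(=O)=O)[C@H](C)CO[Si](C)(C)C(C)(C)C | intermediate
9 | tert-butyl{[(2R,3S)-3-hydroperoxy-2,6-dimethylhept-6-en-1-yl]oxy}dimethylsilane (hydroperoxy alkene) | C=C(C)CC[C@H](OO)[C@H](C)CO[Si](C)(C)C(C)(C)C | intermediate
10 | 4,4,5,5-tetramethyl-2-vinyl-1,3,2-dioxaborolane | C=CB1OC(C)(C)C(C)(C)O1 | starting material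
11 | tert-butyldimethyl{(2R)-2-[(3S,6R)-6-methyl-6-[(2E)-3-(4,4,5,5-tetramethyl-1,3,2-dioxaborolan-2-yl)prop-2-en-1-yl]-1,2-dioxan-3-yl]propoxy}silane (dioxane alkenylboronate) | CC1(C)OB(/C=C/C[C@@]2(C)CC[C@@H]([C@H](C)CO[Si](C)(C)C(C)(C)C)OO2)OC1(C)C | intermediate
12 | 3-[(3R,6S)-6-{(2R)-1-[(tert-butyldimethylsilyl)oxy]propan-2-yl}-3-methyl-1,2-dioxan-3-yl]propanal | O=CCC[C@@]1(C)CC[C@@H]([C@H](C)CO[Si](C)(C)C(C)(C)C)OO1 | intermediate
13 | ethyl 5-bromopentanoate | CCOC(=O)CCCCBr | starting material
14 | ethyl 5-(diethoxyphosphoryl)pentanoate | CCOC(=O)CCCCP(=O)(OCC)OCC | intermediate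
15 | diethyl (5-hydroxy-5-methylhexyl)phosphonate | CCOP(=O)(CCCCC(C)(C)O)OCC | intermediate
16 | diethyl {5-methyl-5-[(triethylsilyl)oxy]hexyl}phosphonate | CCOP(=O)(CCCCC(C)(C)O[Si](CC)(CC)CC)OCC | intermediate
17 | diethyl {1-lithio-5-methyl-5-[(triethylsilyl)oxy]hexyl}phosphonate (α-lithio phosphonate) | CCOP(=O)(OCC)C([Li])CCCC(C)(C)O[Si](CC)(CC)CC | intermediate
18 | diethyl {3-hydroxy-8-methyl-1-[6-{(2R)-1-[(tert-butyldimethylsilyl)oxy]propan-2-yl}-3-methyl-1,2-dioxan-3-yl]-8-[(triethylsilyl)oxy]nonan-4-yl}phosphonate, ring and side chain configured as in 12, mixture at C9 and C10 (β-hydroxyphosphonate) | CCOP(=O)(OCC)C(CCCC(C)(C)O[Si](CC)(CC)CC)C(O)CC[C@@]1(C)CC[C@@H]([C@H](C)CO[Si](C)(C)C(C)(C)C)OO1 | intermediate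
19 | diethyl {8-methyl-1-[(3R,6S)-6-{(2R)-1-[(tert-butyldimethylsilyl)oxy]propan-2-yl}-3-methyl-1,2-dioxan-3-yl]-3-oxo-8-[(triethylsilyl)oxy]nonan-4-yl}phosphonate, both C10 epimers (β-ketophosphonate) | CCOP(=O)(OCC)C(CCCC(C)(C)O[Si](CC)(CC)CC)C(=O)CC[C@@]1(C)CC[C@@H]([C@H](C)CO[Si](C)(C)C(C)(C)C)OO1 | intermediate
20 | 1-[(3R,6S)-6-{(2R)-1-[(tert-butyldimethylsilyl)oxy]propan-2-yl}-3-methyl-1,2-dioxan-3-yl]-8-methyl-4-methylidene-8-[(triethylsilyl)oxy]nonan-3-one (bis-silyl enone) | C=C(CCCC(C)(C)O[Si](CC)(CC)CC)C(=O)CC[C@@]1(C)CC[C@@H]([C@H](C)CO[Si](C)(C)C(C)(C)C)OO1 | intermediate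
21 | 1-[(3R,6S)-6-[(2R)-1-hydroxypropan-2-yl]-3-methyl-1,2-dioxan-3-yl]-8-hydroxy-8-methyl-4-methylidenenonan-3-one (enone diol) | C=C(CCCC(C)(C)O)C(=O)CC[C@@]1(C)CC[C@@H]([C@H](C)CO)OO1 | intermediate
22 | (2S)-2-[(3S,6R)-6-(8-hydroxy-8-methyl-4-methylidene-3-oxononyl)-6-methyl-1,2-dioxan-3-yl]propanoic acid | C=C(CCCC(C)(C)O)C(=O)CC[C@@]1(C)CC[C@@H]([C@H](C)C(=O)O)OO1 | intermediate
23 | aikupikoxide D, methyl (2S)-2-[(3S,6R)-6-(8-hydroxy-8-methyl-4-methylidene-3-oxononyl)-6-methyl-1,2-dioxan-3-yl]propanoate | C=C(CCCC(C)(C)O)C(=O)CC[C@@]1(C)CC[C@@H]([C@H](C)C(=O)OC)OO1 | target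

## Step count and least certain steps

Total: 17 steps. Longest linear sequence: 14 steps (steps 1–8 and 12–17); phosphonate 16 is made in three steps (9–11).

**Step 7 (key step, new method).** The most likely failure is palladium-induced breakdown of the secondary hydroperoxide outpacing the slow insertion of the boronate: loss of water to the C3 ketone through a palladium alkylperoxide, or O–O cleavage in the β-peroxyalkylpalladium species with epoxide formation. Further risks are poor facial selectivity at C6, since the ligand was developed for a planar phenoxide and C3 offers little bias, and oxidation of the carbon–boron bond by the substrate's own hydroperoxide.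
Fallback by known chemistry, from 9 back to 12:
- Epoxidation of the alkene of 9 with mCPBA (NaHCO3, CH2Cl2) gives the epoxy hydroperoxide F1.
- A catalytic sulfonic acid promotes 6-exo opening of the 2,2-disubstituted epoxide at its tertiary carbon by the hydroperoxide, giving the hydroxymethyl dioxane F2; a mixture of C6 epimers is to be expected and is separated by chromatography.
- Dess–Martin oxidation of the required epimer gives the aldehyde F3, and Wittig reaction with Ph3P=CHCO2Et the enoate F4.
- Diimide reduction gives the saturated ester F5, and iBu2AlH at −78 °C returns aldehyde 12.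

This gives up catalyst control at C6 and costs four more steps.

**Step 6.** The most likely failure is slow substitution at the β-branched secondary carbon, so that elimination toward C4, base-induced decomposition of the hydroperoxide formed and a second alkylation to a dialkyl peroxide take over.
Fallback, from 8 back to 9: the peroxide is brought in as a protected nucleophile. 2-Methoxyprop-2-yl hydroperoxide F6, made by ozonolysis of 2,3-dimethylbut-2-ene in methanol, is alkylated by mesylate 8 with CsOH·H2O in DMF to the peroxyketal F7, with inversion at C3. A monoprotected nucleophile cannot be alkylated twice and is more reactive in the dipolar aprotic solvent. Brief treatment with aqueous acetic acid in THF at 0 °C then releases 9; the peroxyketal is expected to hydrolyse faster than the primary silyl ether.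

**Step 14.** The most likely failure is sluggish olefination of the α-branched phosphonate, which leaves time for Michael addition of its anion to enone 20 and for base-induced opening of the dioxane at C3–H.
Fallback, from 12 back to 20: the enone is built without a phosphonate. Silylation of commercial 4-bromo-2-methylbutan-2-ol (TESOTf, 2,6-lutidine) gives the bromide F8, whose Grignard reagent couples with 2,3-dibromopropene (CuI cat.) to the 2-bromoalkene F9. Bromine–lithium exchange (tBuLi, −78 °C), transmetalation with CeCl3 and addition to aldehyde 12 give the allylic alcohol F10, which Dess–Martin oxidation converts into 20. This replaces steps 12–14 by two steps on the main line but brings a more reactive organometallic next to the peroxide.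

**Step 17 (with step 16).** The most likely failure is dipolar cycloaddition of the diazoalkane to the α-methylene ketone, or loss of the enone in the two steps before it.
Fallback, from 19 back to 23: the order is changed so that the enone is made last. Compound 19 is desilylated with HF·pyridine to the diol F11, oxidised (TEMPO, PhI(OAc)2) to the acid F12 and methylated with TMSCHN2 to the ester F13. Olefination with aqueous formaldehyde and K2CO3 then gives 23 directly. The price is a mildly basic last step on the β-peroxy ester.

## Further compounds

F1 | step 7 | tert-butyl{[(2R,3S)-3-hydroperoxy-2-methyl-5-(2-methyloxiran-2-yl)pentyl]oxy}dimethylsilane, both epoxide epimers | CC1(CC[C@H](OO)[C@H](C)CO[Si](C)(C)C(C)(C)C)CO1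
F2 | step 7 | [(3R,6S)-6-{(2R)-1-[(tert-butyldimethylsilyl)oxy]propan-2-yl}-3-methyl-1,2-dioxan-3-yl]methanol | OC[C@@]1(C)CC[C@@H]([C@H](C)CO[Si](C)(C)C(C)(C)C)OO1
F3 | step 7 | (3R,6S)-6-{(2R)-1-[(tert-butyldimethylsilyl)oxy]propan-2-yl}-3-methyl-1,2-dioxane-3-carbaldehyde | O=C[C@@]1(C)CC[C@@H]([C@H](C)CO[Si](C)(C)C(C)(C)C)OO1
F4 | step 7 | ethyl (2E)-3-[(3R,6S)-6-{(2R)-1-[(tert-butyldimethylsilyl)oxy]propan-2-yl}-3-methyl-1,2-dioxan-3-yl]prop-2-enoate | CCOC(=O)/C=C/[C@@]1(C)CC[C@@H]([C@H](C)CO[Si](C)(C)C(C)(C)C)OO1
F5 | step 7 | ethyl 3-[(3R,6S)-6-{(2R)-1-[(tert-butyldimethylsilyl)oxy]propan-2-yl}-3-methyl-1,2-dioxan-3-yl]propanoate | CCOC(=O)CC[C@@]1(C)CC[C@@H]([C@H](C)CO[Si](C)(C)C(C)(C)C)OO1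
F6 | step 6 | 2-methoxyprop-2-yl hydroperoxide | COC(C)(C)OO
F7 | step 6 | tert-butyl({(2R,3S)-3-[(2-methoxypropan-2-yl)peroxy]-2,6-dimethylhept-6-en-1-yl}oxy)dimethylsilane | C=C(C)CC[C@H](OOC(C)(C)OC)[C@H](C)CO[Si](C)(C)C(C)(C)C
F8 | step 14 | [(4-bromo-2-methylbutan-2-yl)oxy]triethylsilane | CC(C)(CCBr)O[Si](CC)(CC)CC
F9 | step 14 | [(6-bromo-2-methylhept-6-en-2-yl)oxy]triethylsilane | C=C(Br)CCCC(C)(C)O[Si](CC)(CC)CC
F10 | step 14 | 1-[6-{(2R)-1-[(tert-butyldimethylsilyl)oxy]propan-2-yl}-3-methyl-1,2-dioxan-3-yl]-8-methyl-4-methylidene-8-[(triethylsilyl)oxy]nonan-3-ol, ring and side chain configured as in 12, both C9 epimers | C=C(CCCC(C)(C)O[Si](CC)(CC)CC)C(O)CC[C@@]1(C)CC[C@@H]([C@H](C)CO[Si](C)(C)C(C)(C)C)OO1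
F11 | step 17 | diethyl {8-hydroxy-1-[(3R,6S)-6-[(2R)-1-hydroxypropan-2-yl]-3-methyl-1,2-dioxan-3-yl]-8-methyl-3-oxononan-4-yl}phosphonate | CCOP(=O)(OCC)C(CCCC(C)(C)O)C(=O)CC[C@@]1(C)CC[C@@H]([C@H](C)CO)OO1
F12 | step 17 | (2S)-2-[(3S,6R)-6-[4-(diethoxyphosphoryl)-8-hydroxy-8-methyl-3-oxononyl]-6-methyl-1,2-dioxan-3-yl]propanoic acid | CCOP(=O)(OCC)C(CCCC(C)(C)O)C(=O)CC[C@@]1(C)CC[C@@H]([C@H](C)C(=O)O)OO1
F13 | step 17 | methyl (2S)-2-[(3S,6R)-6-[4-(diethoxyphosphoryl)-8-hydroxy-8-methyl-3-oxononyl]-6-methyl-1,2-dioxan-3-yl]propanoate | CCOP(=O)(OCC)C(CCCC(C)(C)O)C(=O)CC[C@@]1(C)CC[C@@H]([C@H](C)C(=O)OC)OO1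
A1 | alternative 1 | acetonide of (1R,2S)-3-methylcyclohexa-3,5-diene-1,2-diol (diene acetonide) | CC1=CC=C[C@H]2OC(C)(C)O[C@@H]12
A2 | alternative 1 | bicyclic endoperoxide acetonide (2,3-dioxabicyclo[2.2.2]octene) | C[C@]12C=C[C@H](OO1)[C@H]3OC(C)(C)O[C@@H]23
A3 | alternative 2 | acyclic bis-allylic dialkyl peroxide | COC(OC)CC[C@@](C)(C=C)OO[C@@H](C=C)[C@H](C)CO[Si](C)(C)C(C)(C)C
A4 | alternative 2 | 3,6-dihydro-1,2-dioxine | COC(OC)CC[C@@]1(C)C=C[C@@H]([C@H](C)CO[Si](C)(C)C(C)(C)C)OO1
A5 | alternative 3 | oxetane hydroperoxide | C[C@]1(CC[C@H](OO)[C@H](C)CO[Si](C)(C)C(C)(C)C)CCO1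
A6 | alternative 3 | hydroxyethyl dioxane | OCC[C@@]1(C)CC[C@@H]([C@H](C)CO[Si](C)(C)C(C)(C)C)OO1
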